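**Assumptions (one line):** abietane numbering (C1–C20) is used for the quinone half and primed labdane numbering (C1'–C20') for the acid half; the (R)-configured chiral acid in step 3 is taken to give the natural (5S,10S) series (otherwise its mirror image is used) in about 90% ee, and the adduct from the minor enantiomer is removed as a diastereomer after step 14.

## Retrosynthetic overview

1. The bicyclo[3.2.1]octene-dione is cut last, by a perezone-type [5+2] cycloaddition between a hydroxy-para-quinone aldehyde (6-5-6 half) and the terminal vinyl group of (12E)-labda-8(17),12,14-trien-18-oic acid.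
2. The hydroxyquinone comes from a simple para-blocked phenol by an aerobic double C–H oxygenation that makes the C11–O and C14–O bonds; this is the pivotal step.
3. The 6-5-6 phenol comes from 6,7-dehydroferruginol methyl ether by an aryl-shift ring contraction; the abietane tricycle comes from an enantioselective proton-initiated bicyclisation of a homogeranylarene made from 2-isopropylanisole and geranyl chloride.
4. The trienoic acid comes from abietic acid, which supplies C4', C5', C9' and C10': ring C is cleaved at C13=C14, C14 becomes the exocyclic methylene, the isobutyryl unit is excised and the diene is rebuilt by two Wittig reactions.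
5. Ring order: ring C (arene, bought), then rings A and B together, then contraction of ring B from six to five, then the quinone, then the bicyclo[3.2.1]octane.

## Route

**Step 1**
Reactants: 1 2-isopropylanisole
Product: 2 4-(chloromethyl)-1-methoxy-2-(propan-2-yl)benzene
Conditions: (CH2O)n, conc. HCl, ZnCl2 (cat.), AcOH, 50 °C
Reagents that add atoms: formaldehyde (as paraformaldehyde) C=O; hydrogen chloride Cl
Why: Blanc chloromethylation (electrophilic aromatic substitution): the methoxy group directs para and the ortho isopropyl group blocks the other activated side; no stereocentre.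

**Step 2**
Reactants: 2 4-(chloromethyl)-1-methoxy-2-(propan-2-yl)benzene; 3 geranyl chloride
Product: 5 4-[(3E)-4,8-dimethylnona-3,7-dien-1-yl]-1-methoxy-2-(propan-2-yl)benzene, via benzylmagnesium chloride 4 (not isolated)
Conditions: Mg, THF, 0 °C; then 3, Li2CuCl4 (3 mol%), THF, −20 °C to rt
Reagents that add atoms: none
Why: benzylic Grignard formation followed by a Li2CuCl4-catalysed (Kochi-type) SN2 coupling at the primary allylic chloride, which keeps the E-alkene and avoids SN2' attack; no stereocentre.

**Step 3**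
Reactants: 5 4-[(3E)-4,8-dimethylnona-3,7-dien-1-yl]-1-methoxy-2-(propan-2-yl)benzene
Product: 6 (+)-ferruginol methyl ether (12-methoxyabieta-8,11,13-triene; 5S,10S)
Conditions: SbCl5·(R)-3,3'-dichloro-1,1'-bi-2-naphthol (0.5 equiv), CH2Cl2, −78 °C
Reagents that add atoms: none
Why: enantioselective proton-initiated cation–olefin bicyclisation with a chiral Lewis-acid-assisted Brønsted acid: the chair–chair transition state gives the trans ring fusion, the chiral proton donor selects the face of the terminal alkene and so sets C5 (S) and C10 (S), and the Friedel–Crafts closure occurs para to the isopropyl group.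

**Step 4**
Reactants: 6 (+)-ferruginol methyl ether
Product: 7 12-methoxyabieta-6,8,11,13-tetraene (6,7-dehydroferruginol methyl ether)
Conditions: DDQ (1.2 equiv), 1,4-dioxane, 80 °C
Reagents that add atoms: none
Why: DDQ dehydrogenation: hydride abstraction from the para-methoxybenzylic C7 followed by loss of H6 gives the styrene, and C5 and C10 are untouched.

**Step 5**
Reactants: 7 12-methoxyabieta-6,8,11,13-tetraene
Product: 8 (4aS,9R,9aS)-9-(dimethoxymethyl)-6-methoxy-1,1,4a-trimethyl-7-(propan-2-yl)-2,3,4,4a,9,9a-hexahydro-1H-fluorene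
Conditions: PhI(OH)OTs (1.2 equiv), MeOH/HC(OMe)3, 0 °C
Reagents that add atoms: methanol CO
Why: hypervalent-iodine oxidative ring contraction of a 1,2-dihydronaphthalene (aryl 1,2-shift): the trivalent iodine adds to C6 on the open α face, methanol adds to C7, and the equatorial C6–I bond lies anti to the C7–aryl bond so that C8 migrates to C6 with inversion, which sets C6 (R) and leaves C7 as the dimethyl acetal.

**Step 6**
Reactants: 8 the methyl ether acetal
Product: 9 (4aS,9R,9aS)-9-(dimethoxymethyl)-1,1,4a-trimethyl-7-(propan-2-yl)-2,3,4,4a,9,9a-hexahydro-1H-fluoren-6-ol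
Conditions: NaSEt (5 equiv), DMF, 120 °C; then aq. NH4Cl
Reagents that add atoms: none
Why: SN2 O-demethylation of the aryl methyl ether by ethanethiolate; the acetal and all stereocentres are inert to the basic conditions.

**Step 7**
Reactants: 9 the phenol acetal
Product: 13 hydroxyquinone aldehyde (taiwaniaquinone A skeleton; 5S,6R,10S), via ortho-quinone 10 (not isolated), via benzenetriol 11 (not isolated), via hydroxyquinone acetal 12 (not isolated)
Conditions: [Cu(MeCN)4]PF6 (20 mol%), N,N'-di-tert-butylethylenediamine (40 mol%), O2 (1 atm), CH2Cl2, rt; then MeCN/H2O, NaHCO3, O2, rt; then 2 M HCl, THF, rt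
Reagents that add atoms: dioxygen O=O; water O
Why: Proposed new method: a side-on peroxo-dicopper species (tyrosinase-type, formed from monovalent copper, the diamine and O2) oxygenates the phenolate at C11, the only free ortho carbon, to give ortho-quinone 10; water then adds in conjugate fashion at C14 (the only unsubstituted ring carbon, β to the C12 carbonyl) and triol 11 is re-oxidised by O2 to the 2-hydroxy-1,4-quinone 12, just as dopaquinone becomes topaquinone in copper amine oxidase cofactor biogenesis, after which acid frees the aldehyde; the closest known reaction type is the copper/diamine-catalysed aerobic ortho-oxygenation of phenols to ortho-quinones, which has not been taken in one pot to a hydroxy-para-quinone on a para-blocked phenol, and no stereocentre is touched because the acetal keeps C6–H non-acidic during the oxidation.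

**Step 8**
Reactants: 14 (−)-abietic acid
Product: 16 13,14-dioxo-13,14-secoabiet-7-en-18-oic acid (C14 aldehyde on C8 and C13 isopropyl ketone), via 13α,14α-diol 15 (not isolated)
Conditions: OsO4 (2 mol%), NaIO4 (2.5 equiv), 2,6-lutidine, 1,4-dioxane/H2O, rt
Reagents that add atoms: osmium tetroxide O=[Os](=O)(=O)=O; sodium periodate [Na+].[O-]I(=O)(=O)=O
Why: Lemieux–Johnson oxidative cleavage: OsO4 dihydroxylates the more electron-rich and more exposed C13=C14 end of the diene (drawn on the α face; either face gives the same product) and periodate cleaves the diol, after which the remaining C7=C8 bond is a deactivated enal; C4, C5, C9 and C10 come unchanged from the chiral pool.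

**Step 9**
Reactants: 16 the seco keto-enal acid
Product: 18 (1R,4aR,5S,8aR)-1,4a-dimethyl-6-methylidene-5-(4-methyl-3-oxopentyl)decahydronaphthalene-1-carboxylic acid, via tosylhydrazone 17 (not isolated)
Conditions: TsNHNH2 (1.05 equiv), EtOH, rt; then catecholborane (2.5 equiv), CHCl3, 0 °C; NaOAc·3H2O, 60 °C
Reagents that add atoms: none
Why: Kabalka reduction of an α,β-unsaturated tosylhydrazone: the aldehyde condenses far faster than the hindered isopropyl ketone, catecholborane reduces the C=N bond, and loss of sulfinate and N2 from the allylic diazene (retro-ene) delivers hydrogen to C7 and moves the double bond to the exocyclic position.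

**Step 10**
Reactants: 18 the exocyclic-methylene keto acid
Product: 20 (1R,4aR,5S,8aR)-5-(2-hydroxy-4-methyl-3-oxopentyl)-1,4a-dimethyl-6-methylidenedecahydronaphthalene-1-carboxylic acid (both carbinol epimers), via dilithium enolate 19 (not isolated)
Conditions: LiN(iPr)2 (2.3 equiv), THF, −78 °C; then 2-(phenylsulfonyl)-3-phenyloxaziridine, −78 °C; aq. NH4Cl
Reagents that add atoms: 2-(phenylsulfonyl)-3-phenyloxaziridine O=S(=O)(N1OC1c1ccccc1)c1ccccc1
Why: kinetic deprotonation occurs at the methylene rather than the isopropyl methine and the enolate is hydroxylated by the sulfonyloxaziridine (Davis oxidation); the new carbinol centre is a mixture that is destroyed in step 11.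

**Step 11**
Reactants: 20 the α-hydroxy ketone
Product: 21 (1R,4aR,5S,8aR)-1,4a-dimethyl-6-methylidene-5-(2-oxoethyl)decahydronaphthalene-1-carboxylic acid
Conditions: H5IO6 (1.5 equiv), THF/H2O, 0 °C to rt
Reagents that add atoms: none
Why: periodic acid (Malaprade-type) cleavage of the α-hydroxy ketone gives the aldehyde and releases the isobutyryl unit as isobutyric acid; no stereocentre is affected.

**Step 12**
Reactants: 21 the aldehyde acid
Product: 22 (1R,4aR,5S,8aR)-1,4a-dimethyl-6-methylidene-5-[(2E)-3-methyl-4-oxobut-2-en-1-yl]decahydronaphthalene-1-carboxylic acid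
Conditions: Ph3P=C(Me)CHO (2.5 equiv), toluene, 90 °C
Reagents that add atoms: 2-(triphenylphosphoranylidene)propanal CC(C=O)=P(c1ccccc1)(c1ccccc1)c1ccccc1
Why: Wittig olefination with a stabilised ylide, which gives the (E)-trisubstituted enal with the formyl group trans to the ring-bearing chain.

**Step 13**
Reactants: 22 the enal acid
Product: 23 (12E)-labda-8(17),12,14-trien-18-oic acid (4-epimer of trans-communic acid)
Conditions: Ph3PCH3Br (3 equiv), KOtBu (3 equiv), THF, 0 °C to rt; then aq. citric acid
Reagents that add atoms: methyltriphenylphosphonium bromide C[P+](c1ccccc1)(c1ccccc1)c1ccccc1.[Br-]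
Why: Wittig methylenation of the enal carbonyl (1,2-addition) completes the (12'E)-diene while the carboxylate is inert.

**Step 14**
Reactants: 13 hydroxyquinone aldehyde; 23 (12E)-labda-8(17),12,14-trien-18-oic acid
Product: 24 the target CNP0256710.1
Conditions: BF3·OEt2 (1.2 equiv), CH2Cl2, −78 to −30 °C
Reagents that add atoms: none
Why: perezone-type cationic [5+2] cycloaddition: BF3 bound between O11 and O12 turns C8–C9–C11–C12–C13 into an oxidopentadienyl cation, the terminal CH2 (C15') of the diene bonds to C8 and the resulting allyl cation closes on C13 through C14', with approach on the α face anti to the C10 methyl and the remaining C12'=C13' alkene endo under the forming enedione bridge, which sets C8 (S), C13 (R) and C14' (S); the adduct from the minor enantiomer of 13 is a diastereomer and is removed by chromatography.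

## Compound list

1 | 2-isopropylanisole | COc1ccccc1C(C)C | starting material
2 | 4-(chloromethyl)-1-methoxy-2-(propan-2-yl)benzene | COc1ccc(CCl)cc1C(C)C | intermediate
3 | geranyl chloride, (2E)-1-chloro-3,7-dimethylocta-2,6-diene | CC(C)=CCC/C(C)=C/CCl | starting material
4 | [4-methoxy-3-(propan-2-yl)benzyl]magnesium chloride | COc1ccc(C[Mg]Cl)cc1C(C)C | intermediate
5 | 4-[(3E)-4,8-dimethylnona-3,7-dien-1-yl]-1-methoxy-2-(propan-2-yl)benzene | COc1ccc(CC/C=C(\C)CCC=C(C)C)cc1C(C)C | intermediate
6 | (+)-ferruginol methyl ether, (4bS,8aS)-3-methoxy-4b,8,8-trimethyl-2-(propan-2-yl)-4b,5,6,7,8,8a,9,10-octahydrophenanthrene | CC(C)c1cc2c(cc1OC)[C@@]1(C)CCCC(C)(C)[C@@H]1CC2 | intermediate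
7 | 12-methoxyabieta-6,8,11,13-tetraene, (4bS,8aS)-3-methoxy-4b,8,8-trimethyl-2-(propan-2-yl)-4b,5,6,7,8,8a-hexahydrophenanthrene | CC(C)c1cc2c(cc1OC)[C@@]1(C)CCCC(C)(C)[C@@H]1C=C2 | intermediate
8 | (4aS,9R,9aS)-9-(dimethoxymethyl)-6-methoxy-1,1,4a-trimethyl-7-(propan-2-yl)-2,3,4,4a,9,9a-hexahydro-1H-fluorene | CC(C)c1cc2c(cc1OC)[C@@]1(C)CCCC(C)(C)[C@@H]1[C@H]2C(OC)OC | intermediate
9 | (4aS,9R,9aS)-9-(dimethoxymethyl)-1,1,4a-trimethyl-7-(propan-2-yl)-2,3,4,4a,9,9a-hexahydro-1H-fluoren-6-ol | CC(C)c1cc2c(cc1O)[C@@]1(C)CCCC(C)(C)[C@@H]1[C@H]2C(OC)OC | intermediate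
10 | (4aS,9R,9aS)-9-(dimethoxymethyl)-1,1,4a-trimethyl-7-(propan-2-yl)-2,3,4,4a,9,9a-hexahydro-1H-fluorene-5,6-dione (ortho-quinone) | CC(C)C1=CC2=C(C(=O)C1=O)[C@@]1(C)CCCC(C)(C)[C@@H]1[C@H]2C(OC)OC | intermediate
11 | (4aS,9R,9aS)-9-(dimethoxymethyl)-1,1,4a-trimethyl-7-(propan-2-yl)-2,3,4,4a,9,9a-hexahydro-1H-fluorene-5,6,8-triol | CC(C)c1c(O)c2c(c(O)c1O)[C@@]1(C)CCCC(C)(C)[C@@H]1[C@H]2C(OC)OC | intermediate
12 | (4aS,9R,9aS)-9-(dimethoxymethyl)-6-hydroxy-1,1,4a-trimethyl-7-(propan-2-yl)-2,3,4,4a,9,9a-hexahydro-1H-fluorene-5,8-dione | CC(C)C1=C(O)C(=O)C2=C(C1=O)[C@H](C(OC)OC)[C@H]1C(C)(C)CCC[C@]21C | intermediate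
13 | (4aS,9R,9aS)-6-hydroxy-1,1,4a-trimethyl-5,8-dioxo-7-(propan-2-yl)-2,3,4,4a,5,8,9,9a-octahydro-1H-fluorene-9-carbaldehyde (taiwaniaquinone A skeleton) | CC(C)C1=C(O)C(=O)C2=C(C1=O)[C@H](C=O)[C@H]1C(C)(C)CCC[C@]21C | intermediate
14 | (−)-abietic acid, abieta-7,13-dien-18-oic acid | CC(C)C1=CC2=CC[C@@H]3[C@](C)(CCC[C@@]3(C)C(=O)O)[C@H]2CC1 | starting material
15 | 13α,14α-dihydroxyabiet-7-en-18-oic acid | O[C@@H]1C2=CC[C@@H]3[C@](C)(CCC[C@@]3(C)C(=O)O)[C@H]2CC[C@@]1(O)C(C)C | intermediate
16 | 13,14-dioxo-13,14-secoabiet-7-en-18-oic acid (5α-H, 9α-H, 10β-methyl, 4α-carboxyl as in abietic acid) | O=CC1=CC[C@@H]2[C@](C)(CCC[C@@]2(C)C(=O)O)[C@H]1CCC(=O)C(C)C | intermediate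
17 | (E)-tosylhydrazone of the C14 aldehyde of 16 | Cc1ccc(cc1)S(=O)(=O)N/N=C/C1=CC[C@@H]2[C@](C)(CCC[C@@]2(C)C(=O)O)[C@H]1CCC(=O)C(C)C | intermediate
18 | (1R,4aR,5S,8aR)-1,4a-dimethyl-6-methylidene-5-(4-methyl-3-oxopentyl)decahydronaphthalene-1-carboxylic acid | C=C1CC[C@@H]2[C@](C)(CCC[C@@]2(C)C(=O)O)[C@H]1CCC(=O)C(C)C | intermediate
19 | dilithium salt of 18 (carboxylate and Z-enolate toward the methylene) | [Li+].[Li+].C=C1CC[C@@H]2[C@](C)(CCC[C@@]2(C)C(=O)[O-])[C@H]1C/C=C(\[O-])C(C)C | intermediate
20 | (1R,4aR,5S,8aR)-5-(2-hydroxy-4-methyl-3-oxopentyl)-1,4a-dimethyl-6-methylidenedecahydronaphthalene-1-carboxylic acid (mixture of carbinol epimers) | C=C1CC[C@@H]2[C@](C)(CCC[C@@]2(C)C(=O)O)[C@H]1CC(O)C(=O)C(C)C | intermediate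
21 | (1R,4aR,5S,8aR)-1,4a-dimethyl-6-methylidene-5-(2-oxoethyl)decahydronaphthalene-1-carboxylic acid | C=C1CC[C@@H]2[C@](C)(CCC[C@@]2(C)C(=O)O)[C@H]1CC=O | intermediate
22 | (1R,4aR,5S,8aR)-1,4a-dimethyl-6-methylidene-5-[(2E)-3-methyl-4-oxobut-2-en-1-yl]decahydronaphthalene-1-carboxylic acid | C=C1CC[C@@H]2[C@](C)(CCC[C@@]2(C)C(=O)O)[C@H]1C/C=C(\C)C=O | intermediate
23 | (1R,4aR,5S,8aR)-1,4a-dimethyl-6-methylidene-5-[(2E)-3-methylpenta-2,4-dien-1-yl]decahydronaphthalene-1-carboxylic acid, (12E)-labda-8(17),12,14-trien-18-oic acid | C=C1CC[C@@H]2[C@](C)(CCC[C@@]2(C)C(=O)O)[C@H]1C/C=C(\C)C=C | intermediate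
24 | CNP0256710.1, the [5+2] adduct of 13 and 23 (C8 S, C13 R, C14' S; ethano bridge on the α face, dienyl residue endo) | C=C1CC[C@@H]2[C@](C)(CCC[C@@]2(C)C(=O)O)[C@H]1C/C=C(\C)[C@@H]1C[C@@]23C(=O)[C@]1(C(C)C)C(=O)C(O)=C2[C@@]1(C)CCCC(C)(C)[C@@H]1[C@H]3C=O | target

## Step count and risks

Total step count: 14 (quinone half 7, acid half 6, union 1). Longest linear sequence: 8 steps (steps 1–7, then step 14).

**Step 7 (proposed new oxygenation).** The ortho-quinone may couple with unreacted phenol, or the hydration at the hindered C14 may be slow. The fallback uses known chemistry and sets out from 9. o-Iodoxybenzoic acid in DMF, a known regioselective ortho-oxygenation of phenols, gives ortho-quinone 10, which is now isolated. Thiele–Winter acetoxylation (Ac2O, cat. H2SO4) adds acetate at C14 and exchanges the acetal for the geminal diacetate, giving the pentaacetate F1. K2CO3 in MeOH under air removes all acetyl groups, the liberated triol autoxidises to the hydroxyquinone, and work-up with dilute HCl comes back to the route at 13.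

**Step 14 ([5+2] union).** Competing Diels–Alder addition of the diene, carbonyl-ene reaction of the aldehyde, or acid isomerisation of the exocyclic alkene can take over, and C8 is a hindered, fully substituted terminus. The fallback sets out from 13. MeI/Ag2O gives the 12-O-methyl ether F2. F2 and 23 are combined with TiCl4/Ti(OiPr)4 in CH2Cl2 at −78 °C, the chelated alkoxyquinone version of the [5+2] cycloaddition that is established for 2-alkoxy-1,4-benzoquinones and alkenes. Aqueous work-up hydrolyses the O-methyl oxocarbenium of the adduct, and the route is rejoined at 24.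

**Step 5 (ring contraction).** The hindered, rigid trans-fused styrene may give 6,7-dimethoxy addition or arene oxidation instead of the aryl shift. The fallback sets out from 6 and bypasses 7. CrO3 in AcOH oxidises the benzylic C7 to give sugiol methyl ether F3. HCO2Et/NaH gives the hydroxymethylene ketone F4, and TsN3/Et3N (deformylative diazo transfer) gives the diazoketone F5. Irradiation in MeOH (Wolff rearrangement with aryl migration) followed by NaOMe equilibration gives the ring-contracted methyl ester F6. i-Bu2AlH at −78 °C gives the aldehyde F7, and HC(OMe)3/TsOH in MeOH comes back to the route at 8.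

## Further compounds

F1 | step 7 | [(4aS,9R,9aS)-5,6,8-triacetoxy-1,1,4a-trimethyl-7-(propan-2-yl)-2,3,4,4a,9,9a-hexahydro-1H-fluoren-9-yl]methanediyl diacetate (pentaacetate) | CC(C)c1c(OC(C)=O)c2c(c(OC(C)=O)c1OC(C)=O)[C@@]1(C)CCCC(C)(C)[C@@H]1[C@H]2C(OC(C)=O)OC(C)=O
F2 | step 14 | (4aS,9R,9aS)-6-methoxy-1,1,4a-trimethyl-5,8-dioxo-7-(propan-2-yl)-2,3,4,4a,5,8,9,9a-octahydro-1H-fluorene-9-carbaldehyde (12-O-methyl ether of 13) | CC(C)C1=C(OC)C(=O)C2=C(C1=O)[C@H](C=O)[C@H]1C(C)(C)CCC[C@]21C
F3 | step 5 | sugiol methyl ether, 12-methoxyabieta-8,11,13-trien-7-one | CC(C)c1cc2c(cc1OC)[C@@]1(C)CCCC(C)(C)[C@@H]1CC2=O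
F4 | step 5 | 6-(hydroxymethylidene)-12-methoxyabieta-8,11,13-trien-7-one (chelated enol) | CC(C)c1cc2c(cc1OC)[C@@]1(C)CCCC(C)(C)[C@@H]1/C(=C/O)C2=O
F5 | step 5 | 6-diazo-12-methoxyabieta-8,11,13-trien-7-one | CC(C)c1cc2c(cc1OC)[C@@]1(C)CCCC(C)(C)[C@@H]1C(=[N+]=[N-])C2=O
F6 | step 5 | methyl (4aS,9R,9aS)-6-methoxy-1,1,4a-trimethyl-7-(propan-2-yl)-2,3,4,4a,9,9a-hexahydro-1H-fluorene-9-carboxylate | CC(C)c1cc2c(cc1OC)[C@@]1(C)CCCC(C)(C)[C@@H]1[C@H]2C(=O)OC
F7 | step 5 | (4aS,9R,9aS)-6-methoxy-1,1,4a-trimethyl-7-(propan-2-yl)-2,3,4,4a,9,9a-hexahydro-1H-fluorene-9-carbaldehyde | CC(C)c1cc2c(cc1OC)[C@@]1(C)CCCC(C)(C)[C@@H]1[C@H]2C=O
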